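**Assumptions:**
- The target is the cis-(3R,5R) 1,2-dioxolane, with both ring methyls on the same face. I checked this against the target SMILES by CIP analysis and a 3D sense check.
- The CO2H is carried as its methyl ester until the last step.
- The IDPi antipode that delivers (R,R) is found by screening both antipodes.

## Retrosynthetic overview
- The all-E triene is made last by Julia–Kocienski olefination of a PT-sulfone with commercial (2E,4E)-hepta-2,4-dienal. The acid is protected as its methyl ester until the end.
- The only ring, the 1,2-dioxolane, is formed in a single step that sets both quaternary stereocenters. It is a formal [3+2] of a ketone-derived peroxycarbenium ion with methyl 3-methylbut-3-enoate. The peroxycarbenium comes from a methyl ketone and bis(trimethylsilyl) peroxide. This is the proposed new chiral-anion-catalysed peroxy-Prins [3+2].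
- The ketone/sulfone partner comes from 11-bromoundec-1-ene by Wacker oxidation, PT-thioether formation and sulfide oxidation. The sulfone is made before the peroxide exists, so no thiolate ever meets the peroxide.
- Ring order: the dioxolane is formed in Step 4, and the triene (acyclic) is built after it in Step 5.

## Route

**Step 1**
Reactants: 1 (11-bromoundec-1-ene)
Product: 2 (11-bromoundecan-2-one)
Conditions: PdCl2 (10 mol%), CuCl (1 equiv), O2 (1 atm), DMF/H2O 7:1, 25 °C
Reagents that add atoms: water, O (supplies the ketone oxygen; O2 is only the terminal oxidant)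
Why: Wacker–Tsuji oxidation is Markovnikov-selective for a terminal alkene and tolerates a primary bromide. No stereocenter is formed.

**Step 2**
Reactants: 2 (11-bromoundecan-2-one); 3 (1-phenyl-1H-tetrazole-5-thiol, PT-SH)
Product: 4 (11-[(1-phenyltetrazol-5-yl)thio]undecan-2-one)
Conditions: K2CO3, DMF, 25 °C
Reagents that add atoms: PT-SH (reactant 3), Sc1nnnn1-c1ccccc1
Why: Thiolate SN2 displacement of a primary bromide; the ketone is untouched. No stereocenter is formed.

**Step 3**
Reactants: 4 (sulfide)
Product: 5 (11-[(1-phenyltetrazol-5-yl)sulfonyl]undecan-2-one)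
Conditions: (NH4)6Mo7O24·4H2O (10 mol%), 30% aq. H2O2 (6 equiv), EtOH, 0 °C to 25 °C
Reagents that add atoms: hydrogen peroxide, OO
Why: Mo-catalysed peroxide oxidation takes the sulfide to the sulfone. Baeyer–Villiger oxidation of the methyl ketone does not compete under these conditions. No stereocenter is formed.

**Step 4 (key step)**
Reactants: 5 (ketone-sulfone); 6 (methyl 3-methylbut-3-enoate); 7 (bis(trimethylsilyl) peroxide, BTMSP)
Product: 9 (methyl 2-[(3R,5R)-3,5-dimethyl-5-[9-(1-phenyltetrazol-5-yl)sulfonylnonyl]-1,2-dioxolan-3-yl]acetate, cis-dimethyl)
Conditions: IDPi 8 (5 mol% of the enantiomer that gives (3R,5R)-9, converted in situ to its N-SiMe3 form), 7 (1.5 equiv), 6 (3 equiv), CH2Cl2/pentane 1:2, –40 °C, 48 h; quench with Et3N; silica chromatography removes the minor trans diastereomer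
Reagents that add atoms: BTMSP, C[Si](C)(C)OO[Si](C)(C)C (supplies the O–O unit; the two SiMe3 groups leave with the ketone oxygen as (Me3Si)2O)
Why: Proposed new method: the silylated chiral IDPi converts ketone 5 and BTMSP into a tightly ion-paired tertiary silylperoxycarbenium, R(Me)C=O⁺–OSiMe3. The 1,1-disubstituted alkene attacks it through its CH2 terminus in a Markovnikov sense, forming the Ca–C4 bond. The resulting tertiary cation at Cb is captured at once by the silylperoxy terminal oxygen, with loss of Me3Si⁺, which closes the five-membered ring. The confined anion makes the two events near-concerted and discriminates the enantiofaces, which sets Ca and Cb together. The envelope transition state places the chain and CH2CO2Me cis and pseudo-equatorial and the two methyls cis and pseudo-axial, which gives the cis-(3R,5R) isomer. The closest known reactions are peroxycarbenium/alkene [3+2] annulations of peroxyacetals and IDPi-silylium Prins-type cyclisations, applied here to a ketone-derived tertiary peroxycarbenium and a 1,1-disubstituted alkene.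

**Step 5**
Reactants: 9 (dioxolane PT-sulfone); 10 ((2E,4E)-hepta-2,4-dienal)
Product: 11 (methyl 2-[(3R,5R)-3,5-dimethyl-5-[(9E,11E,13E)-hexadeca-9,11,13-trien-1-yl]-1,2-dioxolan-3-yl]acetate)
Conditions: KHMDS (1.05 equiv), DME, –60 °C, then 10 added, warm to 25 °C
Reagents that add atoms: none (aldehyde 10 is a reactant)
Why: Julia–Kocienski olefination with a PT-sulfone gives E-olefins through anti addition, Smiles rearrangement and loss of SO2 and PT-O⁻. With the dienal this gives the E,E,E-triene. The quaternary peroxide stereocenters have no acidic hydrogen and are not affected.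

**Step 6**
Reactants: 11 (triene methyl ester)
Product: 12 (target acid)
Conditions: LiOH·H2O (3 equiv), THF/MeOH/H2O 3:1:1, 0 °C to 20 °C, dark, under argon; acidify to pH 4 with citric acid
Reagents that add atoms: lithium hydroxide, [Li]O; and water, O (the carboxylate oxygen comes from hydroxide)
Why: Saponification of a methyl ester. The dialkyl peroxide and the triene are stable to cold dilute hydroxide, and the stereocenters are not touched.

## Compound list
1 | 11-bromoundec-1-ene | C=CCCCCCCCCCBr | starting material
2 | 11-bromoundecan-2-one | CC(=O)CCCCCCCCCBr | intermediate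
3 | 1-phenyl-1H-tetrazole-5-thiol | Sc1nnnn1-c1ccccc1 | starting material
4 | 11-[(1-phenyltetrazol-5-yl)thio]undecan-2-one | CC(=O)CCCCCCCCCSc1nnnn1-c1ccccc1 | intermediate
5 | 11-[(1-phenyltetrazol-5-yl)sulfonyl]undecan-2-one | CC(=O)CCCCCCCCCS(=O)(=O)c1nnnn1-c1ccccc1 | intermediate
6 | methyl 3-methylbut-3-enoate | C=C(C)CC(=O)OC | starting material
7 | bis(trimethylsilyl) peroxide | C[Si](C)(C)OO[Si](C)(C)C | starting material
8 | BINOL-derived imidodiphosphorimidate (IDPi) organocatalyst, used as a purchased or prepared reagent. The real catalyst carries 3,3'-aryl groups; the SMILES shows only the unsubstituted core, and the axial chirality is not encoded | N(P1(=NS(=O)(=O)C(F)(F)F)Oc2ccc3ccccc3c2-c2c(O1)ccc1ccccc12)P1(=NS(=O)(=O)C(F)(F)F)Oc2ccc3ccccc3c2-c2c(O1)ccc1ccccc12 | starting material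
9 | methyl 2-[(3R,5R)-3,5-dimethyl-5-[9-(1-phenyltetrazol-5-yl)sulfonylnonyl]-1,2-dioxolan-3-yl]acetate | O=S(=O)(c2nnnn2-c3ccccc3)CCCCCCCCC[C@]1(C)C[C@](C)(CC(=O)OC)OO1 | intermediate
10 | (2E,4E)-hepta-2,4-dienal | CC/C=C/C=C/C=O | starting material
11 | methyl 2-[(3R,5R)-3,5-dimethyl-5-[(9E,11E,13E)-hexadeca-9,11,13-trien-1-yl]-1,2-dioxolan-3-yl]acetate | CC/C=C/C=C/C=C/CCCCCCCC[C@]1(C)C[C@](C)(CC(=O)OC)OO1 | intermediate
12 | 2-[(3R,5R)-3,5-dimethyl-5-[(9E,11E,13E)-hexadeca-9,11,13-trien-1-yl]-1,2-dioxolan-3-yl]acetic acid | CC/C=C/C=C/C=C/CCCCCCCC[C@]1(C)C[C@](C)(CC(=O)O)OO1 | target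

## Summary
- **Total steps:** 6.
- **Longest linear sequence:** 6 steps, from 1 to 12.

**Three steps most likely to fail**
1. **Step 4 (proposed new step).** The silylium/peroxycarbenium conditions may cause alkene oligomerisation, isomerisation of 6 to the conjugated ester, or enol-ether formation. Methyl versus n-alkyl face discrimination at the ketone is also hard, and the enantio- and diastereocontrol are unproven.
   - Fallback: a stepwise route using known chemistry.
     - Indium-mediated Barbier allylation of 5 with methyl 3-(bromomethyl)but-3-enoate gives the tertiary homoallylic alcohol, R(Me)C(OH)CH2C(=CH2)CH2CO2Me.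
     - H2O2 with cat. acid converts the tertiary alcohol into the tertiary hydroperoxide at Ca, with the 1,1-disubstituted alkene retained.
     - Hg(OTf)2 then closes the ring by 5-exo peroxymercuration, and NaBH4 demercuration converts the exocyclic CH2–Hg into the Cb methyl (Bloodworth-type).
     - Diastereomers are separated on silica and enantiomers by preparative chiral HPLC.
2. **Step 5 (Julia–Kocienski).** The E,E,E selectivity may be poor, or KHMDS may trigger retro-oxa-Michael opening of the β-peroxy ester.
   - Fallback: carry an ω-OPiv chain through the key step instead of the sulfone, then remove the Piv group, oxidise to the aldehyde and apply Takai–Utimoto iodo-olefination. Suzuki coupling with (1E,3E)-hexa-1,3-dienyl-Bpin then builds the triene with no strong base present.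
3. **Step 6 (saponification).** Retro-Michael ring opening, or triene and peroxide decomposition on workup, could lower the yield.
   - Fallback: use 2-(trimethylsilyl)ethyl 3-methylbut-3-enoate in Step 4 and remove the ester at the end with TBAF buffered with AcOH, which avoids hydroxide entirely.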